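**Retrosynthetic overview**
1. The pyran ring is made last by closing the C5'–C4'' bond: an enantioselective intramolecular phenolic aldol of a β-aryloxy aldehyde gives the target directly, with no protecting group left to remove.
2. Enabling feature: in ring A, O4'–C4'=C5' is an enol whose carbon C5' is the only unsubstituted ring carbon, flanked by the 4'-OH and the ether oxygen on C6'. The C4''–OH lies β to C4' (an aldol retron), and the C6'–O–C6''(CH3)2–C5''H2 tether makes the closure six-membered.
3. The aldehyde comes from a terminal alkyne by anti-Markovnikov hydroboration–oxidation. The O–C6'' bond comes from copper-catalysed tert-propargylation of the 6'-OH while the 4'-OH is masked as a silyl ether.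
4. The acyl chain is installed first by Friedel–Crafts acylation of symmetric 2-methylphloroglucinol. Ring A and the phenyl ring are bought; the pyran ring is the only ring formed.

Key step: step 6

Assumption: 2-methylphloroglucinol is taken as a catalogue compound (otherwise one step from 2,4,6-trihydroxybenzaldehyde by reduction).
Assumption: the bifunctional squaramide in step 6 is defined as the pseudo-enantiomer, quinidine- or quinine-derived, that gives the 4''R configuration.

Step 1
Reactants: 1 2-methylphloroglucinol (2-methylbenzene-1,3,5-triol); 2 3-phenylpropanoyl chloride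
Product: 3 1-(2,4,6-trihydroxy-3-methylphenyl)-3-phenylpropan-1-one (2',4',6'-trihydroxy-3'-methyldihydrochalcone)
Conditions: AlCl3 (3.5 equiv), PhNO2, 0 → 60 °C; then ice/aq. HCl
Reagents that add atoms: 3-phenylpropanoyl chloride (2), O=C(Cl)CCc1ccccc1
Why: Friedel–Crafts C-acylation of the phloroglucinol nucleus, in which the two free ring positions of 1 are equivalent by symmetry so that one regioisomer forms, and the new acyl group deactivates the ring against a second acylation.

Step 2
Reactants: 3 1-(2,4,6-trihydroxy-3-methylphenyl)-3-phenylpropan-1-one
Product: 4 1-[2,6-dihydroxy-3-methyl-4-(triisopropylsilyloxy)phenyl]-3-phenylpropan-1-one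
Conditions: TIPSCl (1.05 equiv), imidazole (2.2 equiv), DMF, −20 → 0 °C
Reagents that add atoms: chlorotri(propan-2-yl)silane (TIPSCl), CC(C)[Si](Cl)(C(C)C)C(C)C
Why: Imidazole-mediated O-silylation should take the 4'-OH, the most acidic phenol (para to the carbonyl) and the only one that cannot hydrogen-bond to the ketone, which blocks the oxygen that would otherwise be alkylated first.

Step 3
Reactants: 4 1-[2,6-dihydroxy-3-methyl-4-(triisopropylsilyloxy)phenyl]-3-phenylpropan-1-one; 5 3-chloro-3-methylbut-1-yne
Product: 6 1-[2-hydroxy-3-methyl-6-(2-methylbut-3-yn-2-yloxy)-4-(triisopropylsilyloxy)phenyl]-3-phenylpropan-1-one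
Conditions: DBU (1.6 equiv), CuCl2·2H2O (1 mol %), MeCN, 0 °C
Reagents that add atoms: 3-chloro-3-methylbut-1-yne (5), C#CC(C)(C)Cl
Why: Copper-catalysed propargylic etherification (through a copper allenylidene) builds the hindered aryl tert-alkyl ether at 0 °C, and the 6'-OH should react in preference to the 2'-OH because the latter is locked in the hydrogen bond to the ketone and buttressed by the 3'-methyl group, the usual order (4' before 6' before 2') in partial alkylation of C-methylated phloroacylphenones.

Step 4
Reactants: 6 1-[2-hydroxy-3-methyl-6-(2-methylbut-3-yn-2-yloxy)-4-(triisopropylsilyloxy)phenyl]-3-phenylpropan-1-one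
Product: 8 3-[3-hydroxy-4-methyl-2-(3-phenylpropanoyl)-5-(triisopropylsilyloxy)phenoxy]-3-methylbutanal, via (E)-alkenyldicyclohexylborane 7 (not isolated)
Conditions: Cy2BH (2.5 equiv, made in the flask from BH3·SMe2 and cyclohexene), THF, 0 °C; then 30% H2O2, pH 7 phosphate buffer, 0 °C
Reagents that add atoms: hydrogen peroxide, OO; dicyclohexylborane, B(C1CCCCC1)C1CCCCC1 (its atoms are carried only by intermediate 7)
Why: Brown hydroboration of the terminal alkyne with a bulky dialkylborane places boron on the terminal carbon and buffered oxidation of the alkenylborane should give the aldehyde, while the 2'-OH is held as its boron chelate with the ketone and pH 7 keeps the β-aryloxy aldehyde from eliminating or cyclising.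

Step 5
Reactants: 8 3-[3-hydroxy-4-methyl-2-(3-phenylpropanoyl)-5-(triisopropylsilyloxy)phenoxy]-3-methylbutanal
Product: 9 3-[3,5-dihydroxy-4-methyl-2-(3-phenylpropanoyl)phenoxy]-3-methylbutanal
Conditions: TBAF (1.2 equiv), AcOH (1.5 equiv), THF, 0 °C; extractive work-up, used without chromatography
Reagents that add atoms: none
Why: Fluoride cleavage of the aryl silyl ether under acetic acid buffering should free the 4'-OH without forming a phenoxide, so that the aldehyde neither closes to racemic carbinol nor loses the phenoxide by β-elimination.

Step 6
Reactants: 9 3-[3,5-dihydroxy-4-methyl-2-(3-phenylpropanoyl)phenoxy]-3-methylbutanal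
Product: 11 (4''R)-2',4',4''-trihydroxy-3',6'',6''-trimethylpyrano[2'',3'':6',5']dihydrochalcone [1-[(4R)-4,5,7-trihydroxy-2,2,6-trimethyl-3,4-dihydro-2H-chromen-8-yl]-3-phenylpropan-1-one], via cyclohexadienone aldol adduct 10 (not isolated)
Conditions: N-[3,5-bis(trifluoromethyl)phenyl]squaramide of 9-amino-9-deoxyepiquinidine or 9-amino-9-deoxyepiquinine (10 mol %, pseudo-enantiomer giving (4''R)-11), CH2Cl2, −30 °C
Reagents that add atoms: none
Why: Proposed new method: the quinuclidine nitrogen acts as a general base on the 4'-OH (the most acidic phenol, para to the ketone) while the squaramide N–H pair hydrogen-bonds the formyl oxygen, and the phenol, reacting as the enol O4'–C4'=C5', adds through C5' to the aldehyde to give dienone 10, which tautomerises to the aromatic carbinol (an intramolecular phenolic aldol, that is a Friedel–Crafts hydroxyalkylation). The closest known reactions are the cinchona squaramide- and thiourea-catalysed enantioselective ortho-hydroxyalkylations of phenols and naphthols with activated carbonyl compounds (isatins, trifluoropyruvates, glyoxals) and the ortho-hydroxyalkylation of magnesium phenoxides by aliphatic aldehydes; new here are the unactivated aldehyde and the intramolecular closure to a chroman-4-ol. The pyran ring closes in the 6-(enolexo)-exo-trig mode, helped by the gem-dimethyl group on C6''. The single stereocentre C4'' is set by the catalyst, which is chosen to present the Si face of the aldehyde to C5' and so give the R carbinol. The step needs site selectivity, chemoselectivity and freedom from elimination: C5' is the only unsubstituted carbon of ring A and is ortho or para to all three ring oxygens, the aldehyde is far more electrophilic than the chelated and doubly ortho-substituted ketone, and the low temperature and weakly basic medium disfavour both β-elimination of the phenoxide from 9 and loss of water from 11 through an ortho-quinone methide.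

**Compound list**
1 | 2-methylphloroglucinol (2-methylbenzene-1,3,5-triol) | Cc1c(O)cc(O)cc1O | starting material
2 | 3-phenylpropanoyl chloride | O=C(Cl)CCc1ccccc1 | starting material
3 | 1-(2,4,6-trihydroxy-3-methylphenyl)-3-phenylpropan-1-one | Cc1c(O)cc(O)c(C(=O)CCc2ccccc2)c1O | intermediate
4 | 1-[2,6-dihydroxy-3-methyl-4-(triisopropylsilyloxy)phenyl]-3-phenylpropan-1-one (4'-O-silyl ether) | Cc1c(O[Si](C(C)C)(C(C)C)C(C)C)cc(O)c(C(=O)CCc2ccccc2)c1O | intermediate
5 | 3-chloro-3-methylbut-1-yne | C#CC(C)(C)Cl | starting material
6 | 1-[2-hydroxy-3-methyl-6-(2-methylbut-3-yn-2-yloxy)-4-(triisopropylsilyloxy)phenyl]-3-phenylpropan-1-one (6'-O-propargyl ether) | Cc1c(O[Si](C(C)C)(C(C)C)C(C)C)cc(OC(C)(C)C#C)c(C(=O)CCc2ccccc2)c1O | intermediate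
7 | (E)-alkenyldicyclohexylborane of 6 (boron on the terminal carbon; the 2'-OH held as its O-dicyclohexylboryl ether) | Cc1c(O[Si](C(C)C)(C(C)C)C(C)C)cc(OC(C)(C)/C=C/B(C2CCCCC2)C2CCCCC2)c(C(=O)CCc2ccccc2)c1OB(C1CCCCC1)C1CCCCC1 | intermediate
8 | 3-[3-hydroxy-4-methyl-2-(3-phenylpropanoyl)-5-(triisopropylsilyloxy)phenoxy]-3-methylbutanal | Cc1c(O[Si](C(C)C)(C(C)C)C(C)C)cc(OC(C)(C)CC=O)c(C(=O)CCc2ccccc2)c1O | intermediate
9 | 3-[3,5-dihydroxy-4-methyl-2-(3-phenylpropanoyl)phenoxy]-3-methylbutanal | Cc1c(O)cc(OC(C)(C)CC=O)c(C(=O)CCc2ccccc2)c1O | intermediate
10 | cyclohexadienone aldol adduct (keto tautomer of 11: C5' sp3 and of transient configuration, C4'=O, C4'' of R configuration) | CC1=C(O)C(C(=O)CCc2ccccc2)=C2OC(C)(C)C[C@@H](O)C2C1=O | intermediate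
11 | (4''R)-2',4',4''-trihydroxy-3',6'',6''-trimethylpyrano[2'',3'':6',5']dihydrochalcone | Cc1c(O)c(C(=O)CCc2ccccc2)c2c(c1O)[C@H](O)CC(C)(C)O2 | target

Total step count: 6. Longest linear sequence: 6 steps (1 → 3 → 4 → 6 → 8 → 9 → 11).

**Steps most likely to fail**

Step 6 (the proposed new method and the riskiest step). What may go wrong: the uncatalysed closure may compete with the catalyst-bound pathway and erode facial selectivity, the amine may trigger β-elimination of the phenoxide from the aldehyde, or the carbinol may lose water through an ortho-quinone methide. Fallback (known chemistry, stereocontrol by resolution instead of catalysis): setting out from 9, closure of the same C5'–C4'' bond under magnesium phenoxide conditions (MgCl2, Et3N, MeCN, 0 °C; the ortho-hydroxyalkylation of magnesium phenoxides by aldehydes) should give the racemic carbinol F1. Preparative chromatography on a chiral stationary phase (amylose tris(3,5-dimethylphenylcarbamate), supercritical CO2/MeOH) should then separate it into 11, where the fallback comes back to the route, and the S enantiomer F2, which is set aside.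

Step 3. What may go wrong: slow O-alkylation of the hindered ortho-acyl phenoxide, partial reaction at the 2'-oxygen, and loss or migration of the silyl group under the amidine base. Fallback (base-free π-allyl chemistry instead of copper allenylidene chemistry; it addresses the reactivity and silyl-loss risks, not the 2'/6' site selectivity, and it bypasses step 4 as well): setting out from 4, Tsuji–Trost O-allylation with 2-methylbut-3-en-2-yl methyl carbonate and Pd(PPh3)4 in THF at 0 °C should give, as the kinetic branched product, the 1,1-dimethylallyl ether F3. Aldehyde-selective Wacker oxidation of its terminal alkene (PdCl2(PhCN)2, CuCl2·2H2O, AgNO2, O2, t-BuOH/MeNO2, rt; the quaternary allylic carbon and the allylic oxygen both direct oxygen to the terminal carbon) comes back to the route at 8.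

Step 4. What may go wrong: reduction of the boron-chelated aryl ketone by excess borane, oxidative damage to the electron-rich ring during the peroxide work-up, and β-elimination of the phenoxide from the new aldehyde. Fallback (redox-neutral catalytic hydration instead of hydroboration–oxidation): setting out from 6, ruthenium-catalysed anti-Markovnikov hydration of the terminal alkyne (CpRu(MeCN)3PF6 with 5,5'-bis(trifluoromethyl)-2,2'-bipyridine, NMP/H2O, 25 °C; through a ruthenium vinylidene) should lead in one operation to 8, where it comes back to the route; no new compound lies on this path (F0).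

Further compounds
F1 | step 6 | racemic 2',4',4''-trihydroxy-3',6'',6''-trimethylpyrano[2'',3'':6',5']dihydrochalcone (racemic carbinol) | Cc1c(O)c(C(=O)CCc2ccccc2)c2c(c1O)C(O)CC(C)(C)O2
F2 | step 6 | (4''S)-2',4',4''-trihydroxy-3',6'',6''-trimethylpyrano[2'',3'':6',5']dihydrochalcone (S enantiomer of 11) | Cc1c(O)c(C(=O)CCc2ccccc2)c2c(c1O)[C@@H](O)CC(C)(C)O2
F3 | step 3 | 1-[2-hydroxy-3-methyl-6-(2-methylbut-3-en-2-yloxy)-4-(triisopropylsilyloxy)phenyl]-3-phenylpropan-1-one (1,1-dimethylallyl ether) | Cc1c(O[Si](C(C)C)(C(C)C)C(C)C)cc(OC(C)(C)C=C)c(C(=O)CCc2ccccc2)c1O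
F0 | step 4 | none | none
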